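Numbering: C1 ketone, C2, C3 (CHMe), cyclobutane C4–C5–C11–C10 (C10 quaternary), C6 (CMe2), C7–C8–C9. Everything rests on one disconnection: the bridge C3–C2–C1 spans C4 and C11, the carbons flanking C5, which are the α,α'-positions of a cyclobutanone whose 3-position is C10. A chiral enamine of an achiral 3-methyl-3-(silyloxymethyl)cyclobutanone would be annulated with (E)-crotonoyl chloride: C3–C4 and C1–C11 form, the six-membered ring closes, and C3, C4, C10 and C11 are set in one operation. The seven-membered ring would later be closed from C9 onto the C5 carbonyl; the bought four-membered ring is never made.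

Key step: step 7

Remark (precursor design): the silyl group is tert-butyldiphenylsilyl, because a larger group on the CH2O arm shields its face of the ring more strongly in step 7 and tolerates the acidic chloride salts present in that step.
Assumption (sense of induction): for step 7 the usual model for enamines of trans-2,5-disubstituted pyrrolidines (attack anti to the ring substituent beside the enamine carbon) is taken, which calls for the (2R,5R)-amine. For step 10 the usual facial model of methyl ketone enol diisopinocampheylborinates is taken, which calls for (−)-Ipc2BCl. The antipodal reagent would be used if a model test showed the opposite sense.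

Step 1
Reactants: 1 3-oxocyclobutane-1-carboxylic acid
Product: 2 methyl 3,3-dimethoxycyclobutane-1-carboxylate
Conditions: HC(OMe)3, MeOH, TsOH·H2O (cat.), reflux
Reagents that add atoms: methanol, CO; trimethyl orthoformate, COC(OC)OC
Why: Fischer esterification and acid-catalysed ketalisation should run in one pot, the orthoformate removing the water; no stereocentre is involved.

Step 2
Reactants: 2 methyl 3,3-dimethoxycyclobutane-1-carboxylate
Product: 3 methyl 3,3-dimethoxy-1-methylcyclobutane-1-carboxylate
Conditions: LiN(iPr)2, THF, −78 °C; MeI, −78 °C to rt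
Reagents that add atoms: iodomethane, CI
Why: Ester enolate alkylation (SN2 on MeI) should install the methyl group of the future C10, the ketal excluding ketone chemistry; the new quaternary carbon lies on the mirror plane and is not stereogenic.

Step 3
Reactants: 3 methyl 3,3-dimethoxy-1-methylcyclobutane-1-carboxylate
Product: 4 (3,3-dimethoxy-1-methylcyclobutyl)methanol
Conditions: LiAlH4, THF, 0 °C
Reagents that add atoms: none
Why: Hydride reduction of the ester should give the neopentyl primary alcohol (the future C9) and leave the ketal untouched.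

Step 4
Reactants: 4 (3,3-dimethoxy-1-methylcyclobutyl)methanol
Product: 5 tert-butyl[(3,3-dimethoxy-1-methylcyclobutyl)methoxy]diphenylsilane
Conditions: TBDPSCl, imidazole, DMAP (cat.), DMF, rt
Reagents that add atoms: tert-butyl(chloro)diphenylsilane, CC(C)(C)[Si](Cl)(c1ccccc1)c1ccccc1
Why: Imidazole-promoted O-silylation of a primary alcohol is routine, and the large silyl group is the element that later differentiates the two faces of the ring.

Step 5
Reactants: 5 tert-butyl[(3,3-dimethoxy-1-methylcyclobutyl)methoxy]diphenylsilane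
Product: 6 3-{[(tert-butyldiphenylsilyl)oxy]methyl}-3-methylcyclobutan-1-one
Conditions: 1 M HCl, THF, rt
Reagents that add atoms: water, O
Why: Acid hydrolysis of the dimethyl ketal should release the achiral cyclobutanone, the TBDPS ether being stable to dilute acid.

Step 6
Reactants: 6 3-{[(tert-butyldiphenylsilyl)oxy]methyl}-3-methylcyclobutan-1-one; 7 (2R,5R)-2,5-dimethylpyrrolidine
Product: 8 (2R,5R)-1-(3-{[(tert-butyldiphenylsilyl)oxy]methyl}-3-methylcyclobut-1-en-1-yl)-2,5-dimethylpyrrolidine, expected as the two interconverting double-bond isomers (C5=C4 and C5=C11, epimers at C10), used crude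
Conditions: TiCl4 (0.55 equiv), Et3N, toluene, 0 °C to rt; filtration under Ar
Reagents that add atoms: none
Why: TiCl4-mediated enamine condensation, with titanium taking up the water and Et3N the HCl, is the dependable way to condense a hindered secondary amine with a ketone; C10 becomes stereogenic, so the two double-bond isomers are diastereomers.

Step 7
Reactants: 8 enamine (reacting as its C5=C4 isomer, 3S at the ring carbon C10); 9 (E)-but-2-enoyl chloride
Product: 11 (1R,4R,5R,7R)-7-{[(tert-butyldiphenylsilyl)oxy]methyl}-4,7-dimethylbicyclo[3.1.1]heptane-2,6-dione, via bicyclic iminium chloride 10 (not isolated)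
Conditions: MeCN, −30 °C to rt, then 60 °C; NaOAc/AcOH buffer (pH 5), H2O, rt
Reagents that add atoms: water, O
Why: Proposed new method: the acid chloride should acylate the enamine nitrogen and the N-acyl enammonium ion should undergo a [3,3] shift (3-aza-Cope; direct Michael attack of C4 on the crotonyl β-carbon leads to the same adduct), forming C3–C4 and leaving an iminium ion with a ketene or acyl chloride terminus at C1, after which the enamine re-forms towards C11 and is C-acylated to give iminium salt 10, hydrolysed by the buffer. The closest known reaction type is the α,α'-annulation of cyclopentanone and cyclohexanone enamines with acryloyl or crotonoyl chloride to bicyclo[3.2.1]octane-2,8-diones and bicyclo[3.3.1]nonane-2,9-diones; it has not been shown on a cyclobutanone enamine or in desymmetrising form, and the strain of the cyclobutene enamine and of the bicyclo[3.1.1]heptane is the open question. The six-membered ring (C1–C2–C3–C4–C5–C11) closes by 6-(enolendo)-exo-trig acylation of C11 by C1, which can occur only on the face that already carries C3, so C4 and C11 are set together. Their absolute configuration and that of C10 follow from two choices made in the first bond formation: the face (anti to CH2OTBDPS, which puts the C10 methyl on the bridge side, controlled by the bulky silyl ether on the adjacent carbon) and the enantiotopic α-carbon that becomes C4 (controlled by the amine, since only in the C5=C4 enamine do the pyrrolidine methyl beside the double bond and the silyloxymethyl group block the same face, and the mismatched C5=C11 isomer drains into it through the iminium ion). C3 is set in the chair-like transition state, in which the methyl of the (E)-crotonyl unit points away from the C10 methyl, towards the C5 side. The step needs face selectivity, enantiotopic-group selectivity and clean mono-annulation, secured respectively by the TBDPS group, the C2-symmetric amine and the absence of external base (which would turn the acid chloride into a vinylketene).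

Step 8
Reactants: 11 (1R,4R,5R,7R)-7-{[(tert-butyldiphenylsilyl)oxy]methyl}-4,7-dimethylbicyclo[3.1.1]heptane-2,6-dione
Product: 12 (1R,4R,5R,7R)-7-(hydroxymethyl)-4,7-dimethylbicyclo[3.1.1]heptane-2,6-dione
Conditions: HF·pyridine, pyridine, THF, 0 °C to rt
Reagents that add atoms: none
Why: Si–O cleavage by acidic fluoride is chosen over basic Bu4NF because the strained, non-enolisable β-diketone would be opened by retro-Claisen attack of hydroxide or alkoxide.

Step 9
Reactants: 12 (1R,4R,5R,7R)-7-(hydroxymethyl)-4,7-dimethylbicyclo[3.1.1]heptane-2,6-dione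
Product: 13 (1R,4R,5R,7R)-4,7-dimethyl-2,6-dioxobicyclo[3.1.1]heptane-7-carbaldehyde
Conditions: DMP, CH2Cl2, 0 °C to rt
Reagents that add atoms: none
Why: Dess–Martin oxidation should give the C9 aldehyde under neutral conditions; C10 is quaternary, so the aldehyde cannot epimerise or enolise.

Step 10
Reactants: 13 (1R,4R,5R,7R)-4,7-dimethyl-2,6-dioxobicyclo[3.1.1]heptane-7-carbaldehyde; 14 3-methylbut-3-en-2-one
Product: 16 (1R,4R,5R,7R)-7-[(1R)-1-hydroxy-4-methyl-3-oxopent-4-en-1-yl]-4,7-dimethylbicyclo[3.1.1]heptane-2,6-dione, via 3-methylbuta-1,3-dien-2-yl diisopinocampheylborinate 15 (not isolated)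
Conditions: 14, (−)-Ipc2BCl, Et3N, Et2O, −78 to 0 °C; then 13, −78 to −20 °C; MeOH, pH 7 buffer (no peroxide)
Reagents that add atoms: none
Why: Boron-mediated aldol addition of a methyl ketone (Paterson aldol): the preformed enol borinate should add only to the aldehyde at low temperature and form C8–C9, reagent control (Re-face attack) setting C9 as R; the work-up is non-oxidative because H2O2 would cause Baeyer–Villiger oxidation of the cyclobutanone, and a C9 epimer would be a separable diastereomer.

Step 11
Reactants: 16 (1R,4R,5R,7R)-7-[(1R)-1-hydroxy-4-methyl-3-oxopent-4-en-1-yl]-4,7-dimethylbicyclo[3.1.1]heptane-2,6-dione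
Product: 17 (1R,4R,5R,7R)-4,7-dimethyl-7-{(1R)-4-methyl-3-oxo-1-[(triethylsilyl)oxy]pent-4-en-1-yl}bicyclo[3.1.1]heptane-2,6-dione
Conditions: TESCl, imidazole, DMF, 0 °C
Reagents that add atoms: chlorotriethylsilane, CC[Si](Cl)(CC)CC
Why: O-Silylation masks the C9 hydroxyl, which would otherwise protonate the copper enolate of step 12 or add to the enone by oxa-Michael reaction.

Step 12
Reactants: 17 (1R,4R,5R,7R)-4,7-dimethyl-7-{(1R)-4-methyl-3-oxo-1-[(triethylsilyl)oxy]pent-4-en-1-yl}bicyclo[3.1.1]heptane-2,6-dione
Product: 18 (1R,2R,6R,7R,8S,11R)-2-hydroxy-3,3,7,11-tetramethyl-6-[(triethylsilyl)oxy]tricyclo[5.4.0.0(2,8)]undecane-4,9-dione (C5 hydroxyl, C7 and C1 ketones, C9 silyl ether)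
Conditions: [(Ph3P)CuH]6, toluene, −40 °C to rt; aq. NH4Cl
Reagents that add atoms: none
Why: Intramolecular reductive aldol reaction: conjugate hydride delivery to the terminal CH2 of the enone should give the C6 copper enolate regiospecifically (C6 now carrying both methyl groups), which the C9 tether holds under the C5 carbonyl so that it adds to the face opposite the three-carbon bridge, forming C5–C6 and the seven-membered ring; the tether fixes C5 (hydroxyl on the bridge side) and puts only C5, not C1, within reach.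

Step 13
Reactants: 18 (1R,2R,6R,7R,8S,11R)-2-hydroxy-3,3,7,11-tetramethyl-6-[(triethylsilyl)oxy]tricyclo[5.4.0.0(2,8)]undecane-4,9-dione
Product: 19 methyl (1R,2R,6R,7R,8S,11R)-3,3,7,11-tetramethyl-4,9-dioxo-6-[(triethylsilyl)oxy]tricyclo[5.4.0.0(2,8)]undecan-2-yl oxalate
Conditions: MeO2CCOCl, DMAP (cat.), pyridine, CH2Cl2, 0 °C to rt
Reagents that add atoms: methyl chlorooxoacetate, COC(=O)C(Cl)=O
Why: Acylation of the tertiary C5 alcohol with the highly reactive oxalyl half-ester chloride should proceed without forming the alkoxide, so the aldol cannot revert.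

Step 14
Reactants: 19 methyl (1R,2R,6R,7R,8S,11R)-3,3,7,11-tetramethyl-4,9-dioxo-6-[(triethylsilyl)oxy]tricyclo[5.4.0.0(2,8)]undecan-2-yl oxalate
Product: 20 (1S,2S,6R,7R,8R,11R)-3,3,7,11-tetramethyl-6-[(triethylsilyl)oxy]tricyclo[5.4.0.0(2,8)]undecane-4,9-dione
Conditions: Bu3SnH, AIBN (cat.), toluene, 110 °C
Reagents that add atoms: none
Why: Radical deoxygenation of a tertiary methyl oxalate with tin hydride (Barton–McCombie type): the C5 radical sits at a bridgehead and can take hydrogen only on the face opposite C6, which gives the required C5–H; no elimination is possible because every β-position is a bridgehead or quaternary.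

Step 15
Reactants: 20 (1S,2S,6R,7R,8R,11R)-3,3,7,11-tetramethyl-6-[(triethylsilyl)oxy]tricyclo[5.4.0.0(2,8)]undecane-4,9-dione
Product: 21 (1S,2S,6R,7R,8R,11R)-6-hydroxy-3,3,7,11-tetramethyltricyclo[5.4.0.0(2,8)]undecane-4,9-dione
Conditions: HF·pyridine, pyridine, THF, 0 °C
Reagents that add atoms: none
Why: Acidic fluoride should cleave the secondary TES ether without base, so the β-hydroxy ketone is not exposed to retro-aldol opening.

Step 16
Reactants: 21 (1S,2S,6R,7R,8R,11R)-6-hydroxy-3,3,7,11-tetramethyltricyclo[5.4.0.0(2,8)]undecane-4,9-dione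
Product: 22 (1S,2S,4R,6R,7R,8R,11R)-4,6-dihydroxy-3,3,7,11-tetramethyltricyclo[5.4.0.0(2,8)]undecan-9-one
Conditions: Me4NBH(OAc)3, MeCN/AcOH (1:1), −30 °C
Reagents that add atoms: none
Why: Evans–Saksena hydroxyl-directed reduction: the borohydride bound to O9 should deliver hydride to the C7 carbonyl from the face of O9, so the new C7 hydroxyl is trans (1,3-anti) to it, which is R; the C1 ketone has no hydroxyl within reach and is inert to this mild hydride.

Step 17
Reactants: 22 (1S,2S,4R,6R,7R,8R,11R)-4,6-dihydroxy-3,3,7,11-tetramethyltricyclo[5.4.0.0(2,8)]undecan-9-one; 23 angelic acid, (2Z)-2-methylbut-2-enoic acid (used in excess; two equivalents are incorporated)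
Product: 26 (1S,2S,4R,6R,7R,8R,11R)-3,3,7,11-tetramethyl-9-oxotricyclo[5.4.0.0(2,8)]undecane-4,6-diyl bis[(2Z)-2-methylbut-2-enoate] (CNP0283599.1), via angelic 2,4,6-trichlorobenzoic anhydride 24 (not isolated), via C9 monoangelate 25 (not isolated)
Conditions: 23 (3 equiv), 2,4,6-Cl3C6H2COCl (3 equiv), Et3N, toluene, rt; then 22, toluene, 80 °C
Reagents that add atoms: (2Z)-2-methylbut-2-enoic acid (angelic acid, second equivalent), C/C=C(/C)C(=O)O
Why: Yamaguchi-type esterification through the preformed mixed anhydride 24, taken in excess and run without DMAP, should transfer one angeloyl group to each hindered secondary hydroxyl (C9 expected first as the less encumbered one, then C7, the order being immaterial), so two equivalents of angelic acid end up in the diester, and the absence of a nucleophilic catalyst avoids the Z to E isomerisation (angelate to tiglate).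

Compound list
1 | 3-oxocyclobutane-1-carboxylic acid | O=C1CC(C(=O)O)C1 | starting material
2 | methyl 3,3-dimethoxycyclobutane-1-carboxylate | COC(=O)C1CC(OC)(OC)C1 | intermediate
3 | methyl 3,3-dimethoxy-1-methylcyclobutane-1-carboxylate | COC(=O)C1(C)CC(OC)(OC)C1 | intermediate
4 | (3,3-dimethoxy-1-methylcyclobutyl)methanol | OCC1(C)CC(OC)(OC)C1 | intermediate
5 | tert-butyl[(3,3-dimethoxy-1-methylcyclobutyl)methoxy]diphenylsilane | COC1(OC)CC(C)(CO[Si](c2ccccc2)(c2ccccc2)C(C)(C)C)C1 | intermediate
6 | 3-{[(tert-butyldiphenylsilyl)oxy]methyl}-3-methylcyclobutan-1-one (achiral) | CC1(CO[Si](c2ccccc2)(c2ccccc2)C(C)(C)C)CC(=O)C1 | intermediate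
7 | (2R,5R)-2,5-dimethylpyrrolidine | C[C@@H]1CC[C@@H](C)N1 | starting material
8 | (2R,5R)-1-(3-{[(tert-butyldiphenylsilyl)oxy]methyl}-3-methylcyclobut-1-en-1-yl)-2,5-dimethylpyrrolidine, mixture of the two double-bond isomers (C10 left undefined; the 3S isomer reacts) | CC(C)(C)[Si](c1ccccc1)(c1ccccc1)OCC1(C)C=C(N2[C@H](C)CC[C@H]2C)C1 | intermediate
9 | (E)-but-2-enoyl chloride | C/C=C/C(Cl)=O | starting material
10 | C5 iminium chloride of dione 11 with (2R,5R)-2,5-dimethylpyrrolidine (C3, C4, C10, C11 as in 11) | [Cl-].CC(C)(C)[Si](c1ccccc1)(c1ccccc1)OC[C@]1(C)[C@@H]2C(=[N+]3[C@H](C)CC[C@H]3C)[C@H]1C(=O)C[C@H]2C | intermediate (not isolated)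
11 | (1R,4R,5R,7R)-7-{[(tert-butyldiphenylsilyl)oxy]methyl}-4,7-dimethylbicyclo[3.1.1]heptane-2,6-dione (C10 methyl on the bridge side, C3 methyl on the C5 side) | CC(C)(C)[Si](c1ccccc1)(c1ccccc1)OC[C@]1(C)[C@@H]2C(=O)[C@H]1C(=O)C[C@H]2C | intermediate
12 | (1R,4R,5R,7R)-7-(hydroxymethyl)-4,7-dimethylbicyclo[3.1.1]heptane-2,6-dione | OC[C@]1(C)[C@@H]2C(=O)[C@H]1C(=O)C[C@H]2C | intermediate
13 | (1R,4R,5R,7R)-4,7-dimethyl-2,6-dioxobicyclo[3.1.1]heptane-7-carbaldehyde | O=C[C@]1(C)[C@@H]2C(=O)[C@H]1C(=O)C[C@H]2C | intermediate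
14 | 3-methylbut-3-en-2-one | CC(=O)C(C)=C | starting material
15 | 3-methylbuta-1,3-dien-2-yl bis[(1R,2S,3R,5R)-isopinocampheyl]borinate | C=C(OB([C@@H]1C[C@@H]2C[C@H]([C@H]1C)C2(C)C)[C@@H]1C[C@@H]2C[C@H]([C@H]1C)C2(C)C)C(C)=C | intermediate (not isolated)
16 | (1R,4R,5R,7R)-7-[(1R)-1-hydroxy-4-methyl-3-oxopent-4-en-1-yl]-4,7-dimethylbicyclo[3.1.1]heptane-2,6-dione | C=C(C)C(=O)C[C@@H](O)[C@]1(C)[C@@H]2C(=O)[C@H]1C(=O)C[C@H]2C | intermediate
17 | (1R,4R,5R,7R)-4,7-dimethyl-7-{(1R)-4-methyl-3-oxo-1-[(triethylsilyl)oxy]pent-4-en-1-yl}bicyclo[3.1.1]heptane-2,6-dione | C=C(C)C(=O)C[C@@H](O[Si](CC)(CC)CC)[C@]1(C)[C@@H]2C(=O)[C@H]1C(=O)C[C@H]2C | intermediate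
18 | (1R,2R,6R,7R,8S,11R)-2-hydroxy-3,3,7,11-tetramethyl-6-[(triethylsilyl)oxy]tricyclo[5.4.0.0(2,8)]undecane-4,9-dione | O=C1C[C@@H](O[Si](CC)(CC)CC)[C@]2(C)[C@@H]3[C@@](O)([C@H]2C(=O)C[C@H]3C)C1(C)C | intermediate
19 | methyl (1R,2R,6R,7R,8S,11R)-3,3,7,11-tetramethyl-4,9-dioxo-6-[(triethylsilyl)oxy]tricyclo[5.4.0.0(2,8)]undecan-2-yl oxalate | O=C1C[C@@H](O[Si](CC)(CC)CC)[C@]2(C)[C@@H]3[C@@](OC(=O)C(=O)OC)([C@H]2C(=O)C[C@H]3C)C1(C)C | intermediate
20 | (1S,2S,6R,7R,8R,11R)-3,3,7,11-tetramethyl-6-[(triethylsilyl)oxy]tricyclo[5.4.0.0(2,8)]undecane-4,9-dione | O=C1C[C@@H](O[Si](CC)(CC)CC)[C@]2(C)[C@@H]3[C@@H]([C@H]2C(=O)C[C@H]3C)C1(C)C | intermediate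
21 | (1S,2S,6R,7R,8R,11R)-6-hydroxy-3,3,7,11-tetramethyltricyclo[5.4.0.0(2,8)]undecane-4,9-dione | O=C1C[C@@H](O)[C@]2(C)[C@@H]3[C@@H]([C@H]2C(=O)C[C@H]3C)C1(C)C | intermediate
22 | (1S,2S,4R,6R,7R,8R,11R)-4,6-dihydroxy-3,3,7,11-tetramethyltricyclo[5.4.0.0(2,8)]undecan-9-one (C7 and C9 hydroxyls trans) | O[C@@H]1C[C@@H](O)[C@]2(C)[C@@H]3[C@@H]([C@H]2C(=O)C[C@H]3C)C1(C)C | intermediate
23 | angelic acid, (2Z)-2-methylbut-2-enoic acid | C/C=C(/C)C(=O)O | starting material
24 | (2Z)-2-methylbut-2-enoic 2,4,6-trichlorobenzoic anhydride | C/C=C(/C)C(=O)OC(=O)c1c(Cl)cc(Cl)cc1Cl | intermediate (not isolated)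
25 | (1S,2S,4R,6R,7R,8R,11R)-4-hydroxy-3,3,7,11-tetramethyl-9-oxotricyclo[5.4.0.0(2,8)]undecan-6-yl (2Z)-2-methylbut-2-enoate (C9 angelate, C7 hydroxyl free) | O[C@@H]1C[C@@H](OC(=O)/C(C)=C\C)[C@]2(C)[C@@H]3[C@@H]([C@H]2C(=O)C[C@H]3C)C1(C)C | intermediate (not isolated)
26 | (1S,2S,4R,6R,7R,8R,11R)-3,3,7,11-tetramethyl-9-oxotricyclo[5.4.0.0(2,8)]undecane-4,6-diyl bis[(2Z)-2-methylbut-2-enoate], CNP0283599.1 | C/C=C(/C)C(=O)O[C@@H]1C[C@@H](OC(=O)/C(C)=C\C)[C@]2(C)[C@@H]3[C@@H]([C@H]2C(=O)C[C@H]3C)C1(C)C | target

Total step count: 17. Longest linear sequence: 17 steps (1 to 26); 7, 9, 14 and 23 enter directly.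

Steps most likely to fail

Step 7. What may go wrong: the strained cyclobutene enamine is acylated on nitrogen or carbon without the second bond closing, or the auxiliary does not distinguish the two α-carbons. The fallback uses known chemistry, sets out from 6 and comes back at 11; it makes the two bonds one at a time. Ketone 6 would be condensed with (S)-1-amino-2-(methoxymethyl)pyrrolidine to the SAMP hydrazone F1. Its lithium azaenolate (LiN(iPr)2, THF, −78 °C) would add to methyl (E)-but-2-enoate in an Enders hydrazone Michael addition to give the ester hydrazone F2, whose diastereomers, still carrying the auxiliary, would be separated by chromatography. Aqueous oxalic acid would release the keto ester F3, LiOH would give the keto acid F4, and oxalyl chloride the keto acid chloride F5. TiCl4/Bu3N would then close C1–C11 by intramolecular C-acylation of the titanium enolate (titanium-mediated Claisen-type acylation), which is irreversible and should give 11.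

Step 12. What may go wrong: the copper enolate is quenched before it cyclises (plain 1,4-reduction), or the aldolate reverts before it is trapped. The fallback sets out from 17 and comes back at 18; the enolate is stored as an enol silane and the ring is closed under Lewis acid. RhCl(PPh3)3-catalysed 1,4-hydrosilylation of the enone with Et3SiH would give the tetrasubstituted triethylsilyl enol ether F6. TiCl4 (CH2Cl2, −78 °C) would then effect an intramolecular Mukaiyama aldol addition of C6 to the C5 ketone, giving 18 after aqueous work-up.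

Step 14. What may go wrong: the bridgehead C5 radical attacks the neighbouring C7 carbonyl (1,2-acyl shift with ring contraction) faster than it is reduced. The fallback sets out from 19 and comes back at 22; the ketone is removed before the radical is made. HF·pyridine would cleave the TES ether of 19 to the hydroxy ketone oxalate F7, Me4NBH(OAc)3 would reduce C7 under direction of the C9 hydroxyl to the diol oxalate F8, and Bu3SnH/AIBN would then deoxygenate C5 to give diol 22 directly, bypassing 20 and 21.

Further compounds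
F1 | step 7 | SAMP hydrazone of 6 (C=N isomer mixture) | COC[C@@H]1CCCN1N=C1CC(C)(CO[Si](c2ccccc2)(c2ccccc2)C(C)(C)C)C1
F2 | step 7 | SAMP hydrazone of methyl (3R)-3-[(1R,2S)-2-{[(tert-butyldiphenylsilyl)oxy]methyl}-2-methyl-4-oxocyclobutyl]butanoate | CC(C)(C)[Si](c1ccccc1)(c1ccccc1)OC[C@]1(C)[C@@H]([C@H](C)CC(=O)OC)C(=NN2CCC[C@H]2COC)C1
F3 | step 7 | methyl (3R)-3-[(1R,2S)-2-{[(tert-butyldiphenylsilyl)oxy]methyl}-2-methyl-4-oxocyclobutyl]butanoate | CC(C)(C)[Si](c1ccccc1)(c1ccccc1)OC[C@]1(C)[C@@H]([C@H](C)CC(=O)OC)C(=O)C1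
F4 | step 7 | (3R)-3-[(1R,2S)-2-{[(tert-butyldiphenylsilyl)oxy]methyl}-2-methyl-4-oxocyclobutyl]butanoic acid | CC(C)(C)[Si](c1ccccc1)(c1ccccc1)OC[C@]1(C)[C@@H]([C@H](C)CC(=O)O)C(=O)C1
F5 | step 7 | (3R)-3-[(1R,2S)-2-{[(tert-butyldiphenylsilyl)oxy]methyl}-2-methyl-4-oxocyclobutyl]butanoyl chloride | CC(C)(C)[Si](c1ccccc1)(c1ccccc1)OC[C@]1(C)[C@@H]([C@H](C)CC(Cl)=O)C(=O)C1
F6 | step 12 | triethylsilyl enol ether of 17 (C7 O-silyl, C6=C7 double bond, C9 OTES, dione core as in 17) | CC[Si](CC)(CC)OC(C[C@@H](O[Si](CC)(CC)CC)[C@]1(C)[C@@H]2C(=O)[C@H]1C(=O)C[C@H]2C)=C(C)C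
F7 | step 14 | C9 hydroxy C7 ketone C5 methyl oxalate (19 without the triethylsilyl group) | O=C1C[C@@H](O)[C@]2(C)[C@@H]3[C@@](OC(=O)C(=O)OC)([C@H]2C(=O)C[C@H]3C)C1(C)C
F8 | step 14 | C7,C9 trans-diol C5 methyl oxalate | O[C@@H]1C[C@@H](O)[C@]2(C)[C@@H]3[C@@](OC(=O)C(=O)OC)([C@H]2C(=O)C[C@H]3C)C1(C)C
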